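**Retrosynthetic overview**

1. Ring atoms are numbered C1 (=C–CO2H) to C10 (C=CH2), with C6 quaternary and C7 the CH–CO2H. Target 20 ⇐ diester 19 (saponification) ⇐ 18 (hydration of a furan-3-ylethynyl group, the masked CH2–C(=O)–furyl chain) ⇐ 17 (methylenation of a C10 ketone).
2. Key disconnection: the C1(CO2R)=C2H pair sits between C10 (ketone level) and the C3=C4 alkene, so it is a propiolate unit inserted into the C10–C3 bond of cyclooct-2-enone 12 (ring atoms C10, C3–C9). The eight-membered ring is expanded to the ten-membered ring by dienamine [2+2] addition, 4π ring opening and vinylogous tautomerisation.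
3. 12 ⇐ cycloheptenone 8 (CH2 insertion of C9) ⇐ silyloxycyclohexene 4 (Ito–Saegusa insertion of C3, which also creates the C3=C4 enone).
4. 4, with both stereocentres (C6, C7), ⇐ catalytic asymmetric Diels–Alder reaction of 2 with 3.
5. Ring order: cyclohexene (C10, C4–C8) → cycloheptenone → cyclooctenone → cyclodecadienone; the furan is attached by Sonogashira coupling.

Key step: step 8

Remark: the absolute configuration is set once, in step 2; C6 and C7 are not touched afterwards (the change of the C6 descriptor from R to S in step 10 is only a change of CIP priorities).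

**Route**

Step 1
Reactants: 1 but-3-en-2-one
Product: 2 2-[(triisopropylsilyl)oxy]buta-1,3-diene
Conditions: TIPSOTf, Et3N, Et2O, 0 °C → rt
Reagents that add atoms: triisopropylsilyl trifluoromethanesulfonate, CC(C)[Si](C(C)C)(C(C)C)OS(=O)(=O)C(F)(F)F
Why: Soft enolisation and O-silylation of the methyl ketone is the standard way to 2-silyloxybutadienes, and the bulky silyl group makes the enol ether robust enough for steps 2–4.

Step 2
Reactants: 2 2-[(triisopropylsilyl)oxy]buta-1,3-diene; 3 ethyl (E)-3-methyl-4-oxobut-2-enoate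
Product: 4 ethyl (1R,6R)-6-formyl-6-methyl-3-[(triisopropylsilyl)oxy]cyclohex-3-ene-1-carboxylate
Conditions: Corey oxazaborolidinium catalyst (o-tolyl-CBS·HNTf2, 15 mol%; the enantiomer that gives (1R,6R)-4 by the pre-transition-state model for α-substituted enals), CH2Cl2, −78 → −40 °C
Reagents that add atoms: none
Why: Catalytic enantioselective Diels–Alder reaction: the Lewis-acid-bound formyl group directs the silyloxy carbon para to the formyl-bearing carbon, suprafacial addition to the (E)-dienophile places CO2Et cis to CH3, and the catalyst shields one face of the enal, so both stereocentres should be set in the required relative and absolute sense.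

Step 3
Reactants: 4 ethyl (1R,6R)-6-formyl-6-methyl-3-[(triisopropylsilyl)oxy]cyclohex-3-ene-1-carboxylate
Product: 5 ethyl (1R,6R)-6-ethynyl-6-methyl-3-[(triisopropylsilyl)oxy]cyclohex-3-ene-1-carboxylate
Conditions: dimethyl (1-diazo-2-oxopropyl)phosphonate, K2CO3, EtOH, 0 °C → rt
Reagents that add atoms: dimethyl (1-diazo-2-oxopropyl)phosphonate, COP(=O)(OC)C(=[N+]=[N-])C(C)=O
Why: Seyferth–Gilbert homologation with the Ohira–Bestmann reagent converts the non-enolisable quaternary aldehyde into the terminal alkyne under conditions too mild to epimerise the ester α-centre or cleave the TIPS enol ether.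

Step 4
Reactants: 5 ethyl (1R,6R)-6-ethynyl-6-methyl-3-[(triisopropylsilyl)oxy]cyclohex-3-ene-1-carboxylate
Product: 6 ethyl (3R,4R)-4-ethynyl-4-methyl-1-[(triisopropylsilyl)oxy]bicyclo[4.1.0]heptane-3-carboxylate
Conditions: Et2Zn, CH2I2, CH2Cl2, 0 °C → rt
Reagents that add atoms: diiodomethane, ICI
Why: Simmons–Smith (Furukawa) cyclopropanation is selective for the electron-rich silyl enol ether; the facial outcome is irrelevant because both cyclopropane stereocentres are destroyed in step 5.

Step 5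
Reactants: 6 ethyl (3R,4R)-4-ethynyl-4-methyl-1-[(triisopropylsilyl)oxy]bicyclo[4.1.0]heptane-3-carboxylate
Product: 8 ethyl (1R,2R)-2-ethynyl-2-methyl-6-oxocyclohept-4-ene-1-carboxylate, via β-chloro ketone 7 (not isolated)
Conditions: FeCl3, DMF, 0 °C → rt; then NaOAc, EtOH, 70 °C
Reagents that add atoms: none
Why: Ito–Saegusa ring expansion: Fe(III) oxidation of the siloxycyclopropane cleaves the internal bond to a ring-enlarged β-keto radical, chlorine transfer and E1cB loss of HCl give the cyclohept-2-enone, so C3 and the C3=C4 enone are placed where the Diels–Alder regiochemistry dictates.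

Step 6
Reactants: 8 ethyl (1R,2R)-2-ethynyl-2-methyl-6-oxocyclohept-4-ene-1-carboxylate
Product: 10 ethyl (1R,2R)-2-ethynyl-2-methyl-6-oxocyclooct-4-ene-1-carboxylate, via α-silyl ketone 9 (not isolated)
Conditions: TMSCHN2, BF3·OEt2, CH2Cl2, −78 → −30 °C; then 1 M HCl, THF, rt
Reagents that add atoms: (trimethylsilyl)diazomethane, C[Si](C)(C)C=[N+]=[N-]
Why: Lewis-acid-promoted diazoalkane ring homologation (Tiffeneau–Demjanov-type 1,2-shift): the saturated α-CH2 should migrate in preference to the vinylic carbon, which keeps the enone conjugated and inserts C9 on the saturated side; acidic work-up removes the C-silyl group.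

Step 7
Reactants: 10 ethyl (1R,2R)-2-ethynyl-2-methyl-6-oxocyclooct-4-ene-1-carboxylate; 11 3-bromofuran
Product: 12 ethyl (1R,2R)-2-[(furan-3-yl)ethynyl]-2-methyl-6-oxocyclooct-4-ene-1-carboxylate
Conditions: Pd(PPh3)2Cl2 (5 mol%), CuI (10 mol%), Et3N, DMF, 60 °C
Reagents that add atoms: none
Why: Sonogashira coupling of the terminal alkyne with the heteroaryl bromide; the tertiary amine base does not add irreversibly to the enone.

Step 8
Reactants: 12 ethyl (1R,2R)-2-[(furan-3-yl)ethynyl]-2-methyl-6-oxocyclooct-4-ene-1-carboxylate; 13 ethyl prop-2-ynoate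
Product: 17 diethyl (1E,3Z,6R,7R)-6-[(furan-3-yl)ethynyl]-6-methyl-10-oxocyclodeca-1,3-diene-1,7-dicarboxylate, via linear dienamine 14 (not isolated), via aminocyclobutene 15 (not isolated), via ring-opened trienamine 16 (not isolated)
Conditions: pyrrolidine, TsOH (cat.), PhH, reflux (Dean–Stark), then evaporate; 13, PhMe, 0 → 80 °C; then AcOH/NaOAc (or 1 M HCl), THF/H2O, rt
Reagents that add atoms: water, O
Why: Proposed new method: the linear dienamine 14 (N–C10=C3–C4=C5) adds through C3 to the propiolate, the allenolate closes on the iminium carbon C10 (Mannich-type 4-exo-trig closure, formal [2+2]) to the cis-fused aminocyclobutene 15, and its donor–acceptor ring opens by thermal conrotatory 4π electrocyclic cleavage of the C10–C3 bond to the ten-membered trienamine 16; protonation at C5 and hydrolysis of the conjugated iminium ion then give 17. The closest known reaction type is the enamine–acetylenic ester two-carbon ring expansion of cyclic ketones (cyclooctanone enamines to cyclodecadienes); new is its use on a 1-amino-1,3-diene, so that the product arrives directly at the dienone oxidation level. No stereocentre is formed and C6/C7 are not involved; the C1=C2 and C3=C4 geometries are under thermodynamic control, because the push–pull enamino ester rotates easily and the trienamine/iminium pair interconverts the isomers, so the E/Z mixtures from either conrotatory mode should funnel into the ring-cis,cis (1E,3Z) dienone. The step needs attack at C3 rather than C5 and [2+2] rather than [4+2]: C5 is neopentyl (next to quaternary C6) and the twisted cis,cis-diene of an eight-membered ring is a poor Diels–Alder diene. The only ketone in 12 is the enone, and the aryl alkyne is inert to the amine and the propiolate.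

Step 9
Reactants: 17 diethyl (1E,3Z,6R,7R)-6-[(furan-3-yl)ethynyl]-6-methyl-10-oxocyclodeca-1,3-diene-1,7-dicarboxylate
Product: 18 diethyl (1E,3Z,6R,7R)-6-[(furan-3-yl)ethynyl]-6-methyl-10-methylidenecyclodeca-1,3-diene-1,7-dicarboxylate
Conditions: Zn, CH2Br2, TiCl4 (Lombardo reagent), THF/CH2Cl2, 0 °C → rt
Reagents that add atoms: dibromomethane, BrCBr
Why: Lombardo–Takai methylenation: the non-basic Zn/Ti gem-dimetallic reagent methylenates ketones in the presence of esters and alkynes and does not deprotonate the vinylogously acidic C5–H2, and C10=O is the only ketone at this stage.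

Step 10
Reactants: 18 diethyl (1E,3Z,6R,7R)-6-[(furan-3-yl)ethynyl]-6-methyl-10-methylidenecyclodeca-1,3-diene-1,7-dicarboxylate
Product: 19 diethyl (1E,3Z,6S,7R)-6-[2-(furan-3-yl)-2-oxoethyl]-6-methyl-10-methylidenecyclodeca-1,3-diene-1,7-dicarboxylate
Conditions: Ph3PAuNTf2 (3 mol%), H2O (5 equiv), 1,4-dioxane, 50 °C
Reagents that add atoms: water, O
Why: Gold(I)-catalysed Markovnikov hydration of the aryl alkyne: oxygen should go to the furyl-bearing alkyne carbon (furyl-stabilised and remote from the neopentyl quaternary centre), which gives the C6–CH2–C(=O)–furyl chain; 6-endo participation of the C7 ester leads to the same carbonyl position.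

Step 11
Reactants: 19 diethyl (1E,3Z,6S,7R)-6-[2-(furan-3-yl)-2-oxoethyl]-6-methyl-10-methylidenecyclodeca-1,3-diene-1,7-dicarboxylate
Product: 20 (1E,3Z,6S,7R)-6-[2-(furan-3-yl)-2-oxoethyl]-6-methyl-10-methylidenecyclodeca-1,3-diene-1,7-dicarboxylic acid
Conditions: LiOH·H2O (6 equiv), THF/EtOH/H2O, 0 → 40 °C; then 1 M HCl to pH 3, 0 °C
Reagents that add atoms: lithium hydroxide, [Li+].[OH-]
Why: Saponification of both ethyl esters (acyl–oxygen cleavage); hydroxide is too weak a base to epimerise the C7 ester α-centre before it is converted into the carboxylate.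

**Compound list**

1 | but-3-en-2-one (methyl vinyl ketone) | CC(=O)C=C | starting material
2 | 2-[(triisopropylsilyl)oxy]buta-1,3-diene | C=CC(=C)O[Si](C(C)C)(C(C)C)C(C)C | intermediate
3 | ethyl (E)-3-methyl-4-oxobut-2-enoate | CCOC(=O)/C=C(\C)C=O | starting material
4 | ethyl (1R,6R)-6-formyl-6-methyl-3-[(triisopropylsilyl)oxy]cyclohex-3-ene-1-carboxylate | C1(O[Si](C(C)C)(C(C)C)C(C)C)C[C@@H](C(=O)OCC)[C@](C)(C=O)CC=1 | intermediate
5 | ethyl (1R,6R)-6-ethynyl-6-methyl-3-[(triisopropylsilyl)oxy]cyclohex-3-ene-1-carboxylate | C1(O[Si](C(C)C)(C(C)C)C(C)C)C[C@@H](C(=O)OCC)[C@](C)(C#C)CC=1 | intermediate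
6 | ethyl (3R,4R)-4-ethynyl-4-methyl-1-[(triisopropylsilyl)oxy]bicyclo[4.1.0]heptane-3-carboxylate (both cyclopropane faces) | C12(O[Si](C(C)C)(C(C)C)C(C)C)C[C@@H](C(=O)OCC)[C@](C)(C#C)CC1C2 | intermediate
7 | ethyl (1R,2R)-4-chloro-2-ethynyl-2-methyl-6-oxocycloheptane-1-carboxylate (C4 epimers) | O=C1C[C@@H](C(=O)OCC)[C@](C)(C#C)CC(Cl)C1 | intermediate
8 | ethyl (1R,2R)-2-ethynyl-2-methyl-6-oxocyclohept-4-ene-1-carboxylate | O=C1C[C@@H](C(=O)OCC)[C@](C)(C#C)CC=C1 | intermediate
9 | ethyl (1R,2R)-2-ethynyl-2-methyl-6-oxo-7-(trimethylsilyl)cyclooct-4-ene-1-carboxylate (C7 epimers) | O=C1C([Si](C)(C)C)C[C@@H](C(=O)OCC)[C@](C)(C#C)CC=C1 | intermediate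
10 | ethyl (1R,2R)-2-ethynyl-2-methyl-6-oxocyclooct-4-ene-1-carboxylate | O=C1CC[C@@H](C(=O)OCC)[C@](C)(C#C)CC=C1 | intermediate
11 | 3-bromofuran | Brc1ccoc1 | starting material
12 | ethyl (1R,2R)-2-[(furan-3-yl)ethynyl]-2-methyl-6-oxocyclooct-4-ene-1-carboxylate | O=C1CC[C@@H](C(=O)OCC)[C@](C)(C#Cc2ccoc2)CC=C1 | intermediate
13 | ethyl prop-2-ynoate (ethyl propiolate) | C#CC(=O)OCC | starting material
14 | ethyl (1R,2R)-2-[(furan-3-yl)ethynyl]-2-methyl-6-(pyrrolidin-1-yl)cycloocta-3,5-diene-1-carboxylate | C1(N2CCCC2)CC[C@@H](C(=O)OCC)[C@](C)(C#Cc2ccoc2)C=CC=1 | intermediate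
15 | diethyl (4R,5R)-5-[(furan-3-yl)ethynyl]-5-methyl-1-(pyrrolidin-1-yl)bicyclo[6.2.0]deca-6,9-diene-4,10-dicarboxylate (cis ring fusion) | C12(N3CCCC3)CC[C@@H](C(=O)OCC)[C@](C)(C#Cc3ccoc3)C=CC1C=C2C(=O)OCC | intermediate
16 | diethyl (6R,7R)-6-[(furan-3-yl)ethynyl]-6-methyl-10-(pyrrolidin-1-yl)cyclodeca-1(10),2,4-triene-1,7-dicarboxylate | C1(N2CCCC2)CC[C@@H](C(=O)OCC)[C@](C)(C#Cc2ccoc2)C=CC=CC=1C(=O)OCC | intermediate
17 | diethyl (1E,3Z,6R,7R)-6-[(furan-3-yl)ethynyl]-6-methyl-10-oxocyclodeca-1,3-diene-1,7-dicarboxylate | O=C1CC[C@@H](C(=O)OCC)[C@](C)(C#Cc2ccoc2)C/C=C\C=C/1C(=O)OCC | intermediate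
18 | diethyl (1E,3Z,6R,7R)-6-[(furan-3-yl)ethynyl]-6-methyl-10-methylidenecyclodeca-1,3-diene-1,7-dicarboxylate | C=C1CC[C@@H](C(=O)OCC)[C@](C)(C#Cc2ccoc2)C/C=C\C=C/1C(=O)OCC | intermediate
19 | diethyl (1E,3Z,6S,7R)-6-[2-(furan-3-yl)-2-oxoethyl]-6-methyl-10-methylidenecyclodeca-1,3-diene-1,7-dicarboxylate | C=C1CC[C@@H](C(=O)OCC)[C@](C)(CC(=O)c2ccoc2)C/C=C\C=C/1C(=O)OCC | intermediate
20 | (1E,3Z,6S,7R)-6-[2-(furan-3-yl)-2-oxoethyl]-6-methyl-10-methylidenecyclodeca-1,3-diene-1,7-dicarboxylic acid (CNP0137484.1) | C=C1CC[C@@H](C(=O)O)[C@](C)(CC(=O)c2ccoc2)C/C=C\C=C/1C(=O)O | target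

**Step count and risks**

Total step count: 11. Longest linear sequence: 11 steps (from 1; 3, 11 and 13 enter as catalogue compounds).

Steps most likely to fail:

1. Step 8 (Proposed new method). The enone may condense to the cross-conjugated dienamine (deprotonation at C9) instead of the linear one, or the linear dienamine may react as a 4π component, so that the propiolate is inserted on the wrong side of C10 or a bridged adduct forms; incomplete vinylogous isomerisation would leave double-bond isomers. The fallback uses known reaction types and runs from 12 back to 17. Copper hydride conjugate reduction of 12 with in situ O-silylation (Stryker's reagent, Me3SiCl) should give the regiodefined silyl enol ether ethyl (1R,2R)-2-[(furan-3-yl)ethynyl]-2-methyl-6-[(trimethylsilyl)oxy]cyclooct-5-ene-1-carboxylate F1. TiCl4-promoted [2+2] cycloaddition of F1 with 13 at −78 °C (silyl enol ether–propiolate cycloaddition) should give the siloxycyclobutene diethyl (4R,5R)-5-[(furan-3-yl)ethynyl]-5-methyl-1-[(trimethylsilyl)oxy]bicyclo[6.2.0]dec-9-ene-4,10-dicarboxylate F2, which on warming in toluene should open to the ring-expanded 2-siloxydiene diethyl (6R,7R)-6-[(furan-3-yl)ethynyl]-6-methyl-10-[(trimethylsilyl)oxy]cyclodeca-1(10),2-diene-1,7-dicarboxylate F3. Dehydrogenation of this dienol silyl ether with DDQ (the 3,5-dienol ether to 4,6-dien-3-one transformation) should then give 17.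

2. Step 6. The vinylic instead of the saturated α-carbon may migrate, or the diazoalkane may add to the enone C=C as a 1,3-dipole, which would give the regioisomeric cyclooctenone or pyrazolines. The fallback runs from 8 back to 12, bypassing 10. Sonogashira coupling of 8 with 11 should give ethyl (1R,2R)-2-[(furan-3-yl)ethynyl]-2-methyl-6-oxocyclohept-4-ene-1-carboxylate F4. Kinetic deprotonation at the only sp3 α-carbon (LDA, −78 °C) and Me3SiCl should give the cross-conjugated dienol silyl ether ethyl (1R,2R)-2-[(furan-3-yl)ethynyl]-2-methyl-6-[(trimethylsilyl)oxy]cyclohepta-4,6-diene-1-carboxylate F5. Simmons–Smith cyclopropanation of its electron-rich enol ether double bond should give ethyl (5R,6R)-5-[(furan-3-yl)ethynyl]-5-methyl-1-[(trimethylsilyl)oxy]bicyclo[5.1.0]oct-2-ene-6-carboxylate F6. Fe(NO3)3-mediated ring opening in the presence of 1,4-cyclohexadiene (the reductive variant of the Ito–Saegusa expansion) cleaves the internal cyclopropane bond and should give 12 with C9 placed unambiguously.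

3. Step 10. The gold-activated alkyne may be attacked by the C3=C4 alkene (1,5-enyne cycloisomerisation) or by the C7 ester carbonyl in the 5-exo mode, which would lead to carbocyclised products or to the regioisomeric ketone. The fallback runs from 17 back to 19, bypassing 18. Hydration is carried out on 17, whose ring alkenes are all electron-poor, to give diethyl (1E,3Z,6S,7R)-6-[2-(furan-3-yl)-2-oxoethyl]-6-methyl-10-oxocyclodeca-1,3-diene-1,7-dicarboxylate F7. Only the ring ketone is part of a vinylogous β-keto ester, so its extended enolate (NaH, PhNTf2) should give selectively the trienyl triflate diethyl (6R,7R)-6-[2-(furan-3-yl)-2-oxoethyl]-6-methyl-10-{[(trifluoromethyl)sulfonyl]oxy}cyclodeca-1(10),2,4-triene-1,7-dicarboxylate F8. Negishi coupling with Me3SiCH2ZnCl (Pd(PPh3)4) should give the allylsilane diethyl (6R,7R)-6-[2-(furan-3-yl)-2-oxoethyl]-6-methyl-10-[(trimethylsilyl)methyl]cyclodeca-1(10),2,4-triene-1,7-dicarboxylate F9. Acid-promoted vinylogous protodesilylation (protonation at C5, loss of silicon from the exocyclic carbon) should then give 19.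

Further compounds
F1 | step 8 | ethyl (1R,2R)-2-[(furan-3-yl)ethynyl]-2-methyl-6-[(trimethylsilyl)oxy]cyclooct-5-ene-1-carboxylate | C1(O[Si](C)(C)C)CC[C@@H](C(=O)OCC)[C@](C)(C#Cc2ccoc2)CCC=1
F2 | step 8 | diethyl (4R,5R)-5-[(furan-3-yl)ethynyl]-5-methyl-1-[(trimethylsilyl)oxy]bicyclo[6.2.0]dec-9-ene-4,10-dicarboxylate | C12(O[Si](C)(C)C)CC[C@@H](C(=O)OCC)[C@](C)(C#Cc3ccoc3)CCC1C=C2C(=O)OCC
F3 | step 8 | diethyl (6R,7R)-6-[(furan-3-yl)ethynyl]-6-methyl-10-[(trimethylsilyl)oxy]cyclodeca-1(10),2-diene-1,7-dicarboxylate | C1(O[Si](C)(C)C)CC[C@@H](C(=O)OCC)[C@](C)(C#Cc2ccoc2)CCC=CC=1C(=O)OCC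
F4 | step 6 | ethyl (1R,2R)-2-[(furan-3-yl)ethynyl]-2-methyl-6-oxocyclohept-4-ene-1-carboxylate | O=C1C[C@@H](C(=O)OCC)[C@](C)(C#Cc2ccoc2)CC=C1
F5 | step 6 | ethyl (1R,2R)-2-[(furan-3-yl)ethynyl]-2-methyl-6-[(trimethylsilyl)oxy]cyclohepta-4,6-diene-1-carboxylate | C1(O[Si](C)(C)C)=C[C@@H](C(=O)OCC)[C@](C)(C#Cc2ccoc2)CC=C1
F6 | step 6 | ethyl (5R,6R)-5-[(furan-3-yl)ethynyl]-5-methyl-1-[(trimethylsilyl)oxy]bicyclo[5.1.0]oct-2-ene-6-carboxylate | C12(O[Si](C)(C)C)CC2[C@@H](C(=O)OCC)[C@](C)(C#Cc3ccoc3)CC=C1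
F7 | step 10 | diethyl (1E,3Z,6S,7R)-6-[2-(furan-3-yl)-2-oxoethyl]-6-methyl-10-oxocyclodeca-1,3-diene-1,7-dicarboxylate | O=C1CC[C@@H](C(=O)OCC)[C@](C)(CC(=O)c2ccoc2)C/C=C\C=C/1C(=O)OCC
F8 | step 10 | diethyl (6R,7R)-6-[2-(furan-3-yl)-2-oxoethyl]-6-methyl-10-{[(trifluoromethyl)sulfonyl]oxy}cyclodeca-1(10),2,4-triene-1,7-dicarboxylate | C1(OS(=O)(=O)C(F)(F)F)CC[C@@H](C(=O)OCC)[C@](C)(CC(=O)c2ccoc2)C=CC=CC=1C(=O)OCC
F9 | step 10 | diethyl (6R,7R)-6-[2-(furan-3-yl)-2-oxoethyl]-6-methyl-10-[(trimethylsilyl)methyl]cyclodeca-1(10),2,4-triene-1,7-dicarboxylate | C1(C[Si](C)(C)C)CC[C@@H](C(=O)OCC)[C@](C)(CC(=O)c2ccoc2)C=CC=CC=1C(=O)OCC
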